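**Retrosynthetic overview**
1. The ester C–O bond is cut first, giving octacosanoic acid 10 and 2-phenylethanol 11; the benzene ring is bought and no ring is built.
2. The strategy rests on the C12–C13 bond of the unbranched C28 acyl chain: two equivalent, unactivated CH2 carbons with no functional handle nearby. This bond is traced back through the C12=C13 alkene 9 to sulfone 5, in which one SO2 group bridges C12 and C13 (Ramberg–Bäcklund).
3. Sulfone 5 comes from sulfide 3, whose two C–S bonds join thiol 1 (C13–C28) and bromo acid 2 (C1–C12).
4. Ring order: the only ring closed is the transient three-membered thiirane 1,1-dioxide (S, C12, C13) inside the key step; it collapses with loss of SO2 in the same flask.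

Key step: step 3

Remark: in the basic media of steps 1 and 3 the carboxylic acids are present as carboxylate salts; they are named and drawn as the free acids obtained after acidic work-up. Episulfone 8 and alkene 9 are drawn as the trans and E isomers; the cis and Z isomers are equally acceptable because step 4 removes the distinction.

**Step 1**
Reactants: 1 1-hexadecanethiol; 2 12-bromododecanoic acid
Product: 3 12-(hexadecylsulfanyl)dodecanoic acid
Conditions: NaOH (2.2 equiv), degassed EtOH–H2O, N2, reflux; then aq. HCl to pH 2
Reagents that add atoms: none
Why: Williamson-type thioether synthesis, in which the thiolate formed by NaOH displaces the unhindered primary bromide by SN2 much faster than carboxylate, hydroxide or ethoxide can, while exclusion of air suppresses disulfide formation.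

**Step 2**
Reactants: 3 12-(hexadecylsulfanyl)dodecanoic acid
Product: 5 12-(hexadecylsulfonyl)dodecanoic acid, via 12-(hexadecylsulfinyl)dodecanoic acid 4 (not isolated)
Conditions: 30% aq. H2O2 (3 equiv), Na2WO4·2H2O (2 mol %), AcOH, 60 °C
Reagents that add atoms: hydrogen peroxide, OO
Why: Tungstate-catalysed peroxide oxidation of a dialkyl sulfide passes through sulfoxide 4 and stops at the sulfone, since the saturated chains and the carboxylic acid offer nothing else to oxidise.

**Step 3**
Reactants: 5 12-(hexadecylsulfonyl)dodecanoic acid
Product: 9 (E)-octacos-12-enoic acid, via 12-bromo-12-(hexadecylsulfonyl)dodecanoic acid 6 (not isolated), via 12-[(1-bromohexadecyl)sulfonyl]dodecanoic acid 7 (not isolated), via trans-episulfone 8 (not isolated)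
Conditions: CBr2F2 (5 equiv), KOH/Al2O3 (excess), t-BuOH–CH2Cl2, 5 °C → rt; then aq. KOH wash; then 1 M HCl
Reagents that add atoms: dibromodifluoromethane, FC(F)(Br)Br (its bromine is carried by 6 and 7 only; no reagent atom remains in 9)
Why: This is the Ramberg–Bäcklund reaction in its one-flask form with in situ halogenation: hydroxide on alumina removes a proton from C12 or C13, the only carbons acidified by the sulfonyl group, and the carbanion takes a bromine atom from CBr2F2 to give 6 or 7. A second deprotonation at the other alpha carbon then displaces bromide in a 1,3-fashion (3-exo-tet) to close the three-membered thiirane 1,1-dioxide 8 (S, C12, C13), which is not a lasting ring and loses SO2 cheletropically to leave the C12=C13 double bond. The closest known reaction type is the conversion of acyclic di-primary-alkyl sulfones into 1,2-dialkylethylenes with KOH/Al2O3 and CBr2F2. No stereocentre is created in the product, and alkene geometry needs no control because step 4 removes it. The only selectivity required is that bromination occurs next to sulfur, and the substrate secures it: 6 and 7 converge on the same episulfone, and the acid is masked as its potassium carboxylate, which is neither brominated nor cleaved (the base-labile phenethyl ester is therefore attached only afterwards). Because the two C–S bonds were made by mild SN2 chemistry, the difficult union of two unactivated sp3 carbons becomes an intramolecular displacement within the sulfur tether.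

**Step 4**
Reactants: 9 (E)-octacos-12-enoic acid
Product: 10 octacosanoic acid
Conditions: H2 (1 atm), Pd/C (10 wt % Pd), THF–EtOAc, 40 °C
Reagents that add atoms: none
Why: Heterogeneous catalytic hydrogenation of an unhindered 1,2-dialkylethylene over Pd/C is facile, leaves the carboxylic acid untouched and converts both geometric isomers (and any vinyl bromide from double bromination) into the same saturated acid.

**Step 5**
Reactants: 10 octacosanoic acid; 11 2-phenylethanol (3 equiv)
Product: 12 2-phenylethyl octacosanoate (phenylethyl n-octacosanoate)
Conditions: p-TsOH·H2O (5 mol %), toluene, reflux, Dean–Stark trap; excess 11 removed by recrystallisation from acetone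
Reagents that add atoms: none
Why: Fischer esterification of an unhindered acid with a primary alcohol is driven to completion by azeotropic removal of water, and neither partner carries an acid-sensitive group.

**Compound list**
1 | 1-hexadecanethiol | CCCCCCCCCCCCCCCCS | starting material
2 | 12-bromododecanoic acid | OC(=O)CCCCCCCCCCCBr | starting material
3 | 12-(hexadecylsulfanyl)dodecanoic acid | CCCCCCCCCCCCCCCCSCCCCCCCCCCCC(=O)O | intermediate
4 | 12-(hexadecylsulfinyl)dodecanoic acid (racemic at sulfur; not isolated) | CCCCCCCCCCCCCCCCS(=O)CCCCCCCCCCCC(=O)O | intermediate
5 | 12-(hexadecylsulfonyl)dodecanoic acid | CCCCCCCCCCCCCCCCS(=O)(=O)CCCCCCCCCCCC(=O)O | intermediate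
6 | 12-bromo-12-(hexadecylsulfonyl)dodecanoic acid (racemic; not isolated) | CCCCCCCCCCCCCCCCS(=O)(=O)C(Br)CCCCCCCCCCC(=O)O | intermediate
7 | 12-[(1-bromohexadecyl)sulfonyl]dodecanoic acid (racemic; not isolated) | CCCCCCCCCCCCCCCC(Br)S(=O)(=O)CCCCCCCCCCCC(=O)O | intermediate
8 | 11-[(2R*,3R*)-1,1-dioxo-3-pentadecylthiiran-2-yl]undecanoic acid (trans-episulfone, racemic; not isolated) | CCCCCCCCCCCCCCC[C@H]1[C@H](CCCCCCCCCCC(=O)O)S1(=O)=O | intermediate
9 | (E)-octacos-12-enoic acid | CCCCCCCCCCCCCCC/C=C/CCCCCCCCCCC(=O)O | intermediate
10 | octacosanoic acid | CCCCCCCCCCCCCCCCCCCCCCCCCCCC(=O)O | intermediate
11 | 2-phenylethanol | OCCc1ccccc1 | starting material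
12 | 2-phenylethyl octacosanoate | CCCCCCCCCCCCCCCCCCCCCCCCCCCC(=O)OCCc1ccccc1 | target

Total step count: 5. Longest linear sequence: 5 steps (1 or 2 → 3 → 5 → 9 → 10 → 12).

**Steps most likely to fail**

Step 3. The potassium carboxylate may bind to the alumina or stay out of solution, so that alpha-deprotonation and bromination are slow while the volatile bromine source escapes. A second bromination may also occur before ring closure, and the released difluorocarbene may be captured on the carboxylate oxygen (the hydroxide wash should cleave any such ester). Fallback: the C12=C13 bond would be made by a Wittig reaction. It sets out from bromo acid 2, which on heating with triphenylphosphine in MeCN should give (11-carboxyundecyl)triphenylphosphonium bromide F1. Double deprotonation with NaN(SiMe3)2 (2.1 equiv, THF, 0 °C) and addition of purchased hexadecanal (−78 °C → rt) should give mainly (Z)-octacos-12-enoic acid F2. Hydrogenation under the conditions of step 4 brings the fallback back to the route at 10.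

Step 4. Traces of sulfur-containing material from step 3 may poison the palladium surface, or the waxy acid may crystallise onto the catalyst and stall the reduction. Fallback: a metal-free diimide reduction setting out from 9, with p-toluenesulfonyl hydrazide and CH3CO2Na in refluxing THF–H2O, which is indifferent to sulfur residues and arrives at 10. It makes no compound outside the list (F0).

Step 5. Conversion may stay incomplete because the sparingly soluble acid does not drive the equilibrium, and acid-catalysed self-etherification of the alcohol may consume the nucleophile and complicate purification. Fallback: irreversible acylation setting out from 10. Oxalyl chloride with catalytic DMF in toluene at 50 °C should give octacosanoyl chloride F3, which with 11, pyridine and catalytic DMAP in CH2Cl2 should give 12.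

**Further compounds**
F1 | step 3 | (11-carboxyundecyl)triphenylphosphonium bromide | OC(=O)CCCCCCCCCCC[P+](c1ccccc1)(c1ccccc1)c1ccccc1.[Br-]
F2 | step 3 | (Z)-octacos-12-enoic acid | CCCCCCCCCCCCCCC/C=C\CCCCCCCCCCC(=O)O
F0 | step 4 | none | none
F3 | step 5 | octacosanoyl chloride | CCCCCCCCCCCCCCCCCCCCCCCCCCCC(=O)Cl
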